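**Assumptions (one line):** the 4-OH of 5-hydroxyvanillin (para to CHO, pKa about 7) is the phenol that reacts in the Mitsunobu coupling. The (R)-diarylprolinol catalyst gives the (2R,3S)-epoxy aldehyde, which is (2S,3S) after reduction. The quinone-methide cyclisation is trans-selective, as in flavonolignan chemistry.

**Retrosynthesis**
1. Palstatin comes from a chalcone by I2/DMSO oxidative cyclisation. The chalcone comes from the benzodioxane aldehyde and phloroacetophenone.
2. The trans-2,3-benzodioxane ring (formed second) arises by DDQ oxidation of the syringol CH2 to a p-quinone methide. The tethered 3'-OH then adds to it, which sets the benzylic centre.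
3. The β-aryl ether is made by Mitsunobu inversion between the 4-OH of 5-hydroxyvanillin and a chiral secondary alcohol.
4. The chiral alcohol comes from hydrogenolysis of a trans-3-aryl glycidol. The glycidol comes from organocatalytic epoxidation of silyl-protected sinapaldehyde, which sets the first stereocentre.

**Step 1**
Reactants: 1 sinapaldehyde; TBSCl
Product: 2 (E)-3-[4-(tert-butyldimethylsilyloxy)-3,5-dimethoxyphenyl]propenal
Conditions: TBSCl, imidazole, DMF, 0 °C to rt
Reagents that add atoms: tert-butyldimethylsilyl chloride, CC(C)(C)[Si](C)(C)Cl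
Why: Silylation masks the phenol, which would otherwise turn the iminium into a deactivated quinone-methide-type species in step 2.

**Step 2**
Reactants: 2; hydrogen peroxide
Product: 3 (2R,3S)-3-[4-(TBSO)-3,5-dimethoxyphenyl]oxirane-2-carbaldehyde
Conditions: (R)-2-{bis[3,5-bis(CF3)phenyl](trimethylsilyloxy)methyl}pyrrolidine (15 mol%), 30% aq. H2O2, CH2Cl2, rt, 36 h
Reagents that add atoms: hydrogen peroxide, OO
Why: Jørgensen–Hayashi iminium-catalysed nucleophilic epoxidation. The catalyst blocks one face of the iminium. HOO⁻ adds, then the enamine closes the 3-exo-tet ring to give the trans-epoxide, which sets the C2 stereocentre that becomes dioxane C3.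

**Step 3**
Reactants: 3
Product: 4 [(2S,3S)-3-[4-(TBSO)-3,5-dimethoxyphenyl]oxiran-2-yl]methanol
Conditions: NaBH4, EtOH, 0 °C, 15 min (crude aldehyde from step 2, not chromatographed)
Reagents that add atoms: none
Why: Chemoselective aldehyde reduction. The epoxide and stereocentres are untouched, and the CIP label changes from R to S only through priority change.

**Step 4**
Reactants: 4; TBSCl
Product: 5 tert-butyl{[(2S,3S)-3-(4-TBSO-3,5-dimethoxyphenyl)oxiran-2-yl]methoxy}dimethylsilane
Conditions: TBSCl, imidazole, DMF, 0 °C to rt
Reagents that add atoms: tert-butyldimethylsilyl chloride, CC(C)(C)[Si](C)(C)Cl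
Why: The primary OH is protected so that the later Mitsunobu reaction occurs only at the secondary OH.

**Step 5**
Reactants: 5; H2
Product: 6 (2R)-1-(TBSO)-3-[4-(TBSO)-3,5-dimethoxyphenyl]propan-2-ol
Conditions: H2 (1 atm), 10% Pd/C, solid NaHCO3, EtOAc, rt
Reagents that add atoms: none (only H is added)
Why: Hydrogenolysis of the activated benzylic C–O bond of the aryl epoxide. The C2–O bond is not broken, so C2 keeps its configuration. The epoxide C3 stereocentre is removed, and the epoxide oxygen becomes the secondary OH.

**Step 6**
Reactants: 6; 7 5-hydroxyvanillin (3,4-dihydroxy-5-methoxybenzaldehyde)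
Product: 8 4-{[(2S)-1-(TBSO)-3-(4-TBSO-3,5-dimethoxyphenyl)propan-2-yl]oxy}-3-hydroxy-5-methoxybenzaldehyde
Conditions: PPh3, DIAD, THF, 0 °C to rt
Reagents that add atoms: none
Why: Mitsunobu etherification proceeds by SN2 with inversion, converting (R)-alcohol 6 into the (S)-aryl ether. The more acidic para-formyl 4-OH reacts, which puts the future O4' on the CH(CH2OR) carbon.

**Step 7**
Reactants: 8
Product: 9 3-hydroxy-4-{[(2S)-1-hydroxy-3-(4-hydroxy-3,5-dimethoxyphenyl)propan-2-yl]oxy}-5-methoxybenzaldehyde
Conditions: TBAF, AcOH (1:1), THF, 0 °C to rt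
Reagents that add atoms: none (only H is added)
Why: Both silyl groups are removed. The free syringol OH is needed for quinone-methide formation in step 8.

**Step 8**
Reactants: 9
Product: 10 (2R,3R)-2-(4-hydroxy-3,5-dimethoxyphenyl)-3-(hydroxymethyl)-5-methoxy-2,3-dihydro-1,4-benzodioxine-7-carbaldehyde
Conditions: DDQ (1.2 equiv), CH2Cl2, 4 Å MS, 0 °C to rt; then aq. NaHCO3 work-up
Reagents that add atoms: none (DDQ removes 2 H)
Why: Proposed new method: DDQ abstracts hydride from the unactivated benzylic CH2 of the 4-alkylsyringol to give a p-quinone methide. The ortho-phenol (3'-OH), tethered through the β-aryl ether, adds 6-exo-trig to the quinone methide (DDQH2 provides acid catalysis). The chair-like transition state, with the CH2OH pseudo-equatorial and controlled by the existing C3 stereocentre, gives the trans (2R,3R) ring. The closest known reactions are DDQ oxidation of 4-alkylphenols to trapped quinone methides and the biomimetic quinone-methide closure of benzodioxane lignans. Here it builds the ring and the benzylic stereocentre from a saturated chain by oxidative C–H etherification.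

**Step 9**
Reactants: 10; 11 2',4',6'-trihydroxyacetophenone
Product: 12 (E)-chalcone, 3-[benzodioxanyl]-1-(2,4,6-trihydroxyphenyl)prop-2-en-1-one
Conditions: KOH (6 equiv), EtOH/H2O, rt, N2, 48 h; acidify to pH 4 with HCl
Reagents that add atoms: none
Why: Claisen–Schmidt aldol condensation. Rt and short exposure to base avoid quinone-methide epimerisation at the benzylic centre.

**Step 10**
Reactants: 12
Product: 13 palstatin
Conditions: I2 (0.2 equiv), DMSO, 130 °C, 1–2 h
Reagents that add atoms: none
Why: The 2'-OH chalcone cyclises by oxa-Michael addition to the flavanone. I2/DMSO then oxidises it to the flavone (oxidative cyclisation). The flavone is achiral at C-ring, and the dioxane stereocentres are untouched.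

**Stereochemistry check:** Dioxane C3 (R) is set by the catalyst in step 2. It is retained in step 5, inverted in step 6, and untouched afterwards. Dioxane C2 (R) is set in step 8 by trans closure. Both centres are (R,R), as in the target SMILES.

**Compound list**
1 | sinapaldehyde | COc1cc(/C=C/C=O)cc(OC)c1O | starting material
2 | (E)-3-[4-(TBSO)-3,5-dimethoxyphenyl]propenal | COc1cc(/C=C/C=O)cc(OC)c1O[Si](C)(C)C(C)(C)C | intermediate
3 | (2R,3S)-3-[4-(TBSO)-3,5-dimethoxyphenyl]oxirane-2-carbaldehyde | O=C[C@@H]1O[C@H]1c1cc(OC)c(O[Si](C)(C)C(C)(C)C)c(OC)c1 | intermediate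
4 | [(2S,3S)-3-[4-(TBSO)-3,5-dimethoxyphenyl]oxiran-2-yl]methanol | OC[C@@H]1O[C@H]1c1cc(OC)c(O[Si](C)(C)C(C)(C)C)c(OC)c1 | intermediate
5 | primary TBS ether of 4 | CC(C)(C)[Si](C)(C)OC[C@@H]1O[C@H]1c1cc(OC)c(O[Si](C)(C)C(C)(C)C)c(OC)c1 | intermediate
6 | (2R)-1-(TBSO)-3-[4-(TBSO)-3,5-dimethoxyphenyl]propan-2-ol | CC(C)(C)[Si](C)(C)OC[C@H](O)Cc1cc(OC)c(O[Si](C)(C)C(C)(C)C)c(OC)c1 | intermediate
7 | 5-hydroxyvanillin | COc1cc(C=O)cc(O)c1O | starting material
8 | Mitsunobu aryl ether (S) | CC(C)(C)[Si](C)(C)OC[C@H](Cc1cc(OC)c(O[Si](C)(C)C(C)(C)C)c(OC)c1)Oc1c(OC)cc(C=O)cc1O | intermediate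
9 | desilylated aryl ether (S) | OC[C@H](Cc1cc(OC)c(O)c(OC)c1)Oc1c(OC)cc(C=O)cc1O | intermediate
10 | trans-benzodioxane aldehyde (2R,3R) | COc1cc([C@H]2Oc3cc(C=O)cc(OC)c3O[C@@H]2CO)cc(OC)c1O | intermediate
11 | 2',4',6'-trihydroxyacetophenone | CC(=O)c1c(O)cc(O)cc1O | starting material
12 | chalcone | COc1cc([C@H]2Oc3cc(/C=C/C(=O)c4c(O)cc(O)cc4O)cc(OC)c3O[C@@H]2CO)cc(OC)c1O | intermediate
13 | palstatin | COc1cc([C@H]2Oc3cc(-c4cc(=O)c5c(O)cc(O)cc5o4)cc(OC)c3O[C@@H]2CO)cc(OC)c1O | target

**Total steps:** 10 (steps 2 and 3 can be telescoped).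
**Longest linear sequence:** 10, from sinapaldehyde. The other building blocks, 7 and 11, are commercial.

**Three steps most likely to fail**
1. **Step 8 (DDQ cyclisation, the new step).** The β-oxygen deactivates the benzylic CH2, and the quinone methide can tautomerise to the enol ether or form a ketal.
 Fallback (known chemistry): open epoxide 5 at the benzylic carbon with the 3-OH of 4-O-allyl-5-hydroxyvanillin. Then remove the allyl group with Pd(0) and close the ring by intramolecular Mitsunobu at C2. Double inversion from the (2S,3S)-epoxide gives the same (2R,3R) trans dioxane.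
2. **Step 6 (Mitsunobu on a hindered 2,6-disubstituted phenol).** Elimination or reaction at the 3-OH are the risks.
 Fallback: convert alcohol 6 to its nosylate and alkylate 5-bromovanillin (Cs2CO3, DMF). Then convert the aryl bromide to the phenol with Cu-catalysed hydroxylation, which reveals the 3-OH with unambiguous regiochemistry.
3. **Steps 9–10 (flavone formation on an unprotected polyphenol).** Low yields or benzylic epimerisation under base or HI are the risks.
 Fallback: oxidise aldehyde 10 to the methyl ester (Pinnick oxidation, then TMSCHN2). Claisen-condense it with 2-hydroxy-4,6-bis(MOM-oxy)acetophenone (LiHMDS) to the 1,3-diketone. Cyclodehydrate with acid, which also removes the MOM groups (Baker–Venkataraman-type C-ring construction).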